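**Plan**

- Numbering: C1 bears C7H2OBz, C2 is the vinylic CH, then C3(OH), C4(OH), C5(OBz) and C6(OH) follow round the ring.
- Enabling feature: removing C1 from the cyclohexene leaves C2 and C6 as the olefinic carbons of a cyclopentene oxygenated at C3, C4 and C5. O6 lies on the same ring face as the C5 benzoate, so that ester can deliver its own carbonyl oxygen to C6.
- Cuts, in order: O7–benzoyl; C1–C7 (back to a C1 vinyl bromide); C6–O6 with C2–C6 re-bonded (cyclohexene back to a 6,6-dibromobicyclo[3.1.0]hexane); C1–C2 and C1–C6 (dibromocarbene); C2=C6 (metathesis of a 1,6-diene).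
- Forward: methyl α-D-mannopyranoside is opened to the acyclic diene. The cyclopentene closes first and the cyclopropane second. Silver-induced expansion merges both into the cyclohexene, and then C7, the O7 benzoate and deprotection follow.
- Stereochemistry: C5, C4 and C3 are C2, C3 and C4 of D-mannose and are never touched. The O5 benzoate is placed on the pyranoside by the axial-ester opening of a 2,3-orthobenzoate. C6 is set in the key step by a cis-fused dioxolanylium ion.

Key step: step 9

Remark on the chemistry: all carbocycles keep the target numbering. Mannose C1, C2, C3, C4 and C5 become C6, C5, C4, C3 and C2. O4, O5 and O6 share one ring face and O3 lies on the other.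

Step 1
Reactants: 1 methyl α-D-mannopyranoside
Product: 2 methyl 6-deoxy-6-iodo-α-D-mannopyranoside
Conditions: I2, PPh3, imidazole, THF, 65 °C
Reagents that add atoms: iodine, II
Why: Garegg–Samuelsson (Appel-type) iodination, in which the bulky alkoxyphosphonium ion forms and is displaced only at the primary O6 position, so the three secondary hydroxyls and all stereocentres stay untouched.

Step 2
Reactants: 2 methyl 6-deoxy-6-iodo-α-D-mannopyranoside; 3 trimethyl orthobenzoate
Product: 5 methyl 2-O-benzoyl-6-deoxy-6-iodo-α-D-mannopyranoside, via 2,3-orthobenzoate 4 (not isolated)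
Conditions: PhC(OMe)3, camphorsulfonic acid (cat.), MeCN, rt; then 80% aq AcOH, 0 °C → rt
Reagents that add atoms: trimethyl orthobenzoate 3, COC(OC)(OC)c1ccccc1; water, O
Why: Acid-catalysed orthoester exchange can bridge only the cis-2,3-diol, and kinetically controlled hydrolysis of such a cis-fused cyclic orthoester opens to the axial ester and the equatorial alcohol, which places the benzoate on O2 (the future O5) as is routine for manno- and rhamnopyranosides.

Step 3
Reactants: 5 methyl 2-O-benzoyl-6-deoxy-6-iodo-α-D-mannopyranoside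
Product: 6 methyl 2-O-benzoyl-6-deoxy-6-iodo-3,4-bis-O-(methoxymethyl)-α-D-mannopyranoside
Conditions: MOMCl, iPr2NEt, Bu4NI (cat.), CH2Cl2, 0 → 35 °C
Reagents that add atoms: chloromethyl methyl ether, COCCl
Why: Standard methoxymethyl ether formation with a hindered amine base, iodide catalysis (iodomethyl methyl ether in situ) keeping the reaction fast and cool enough that the O2 to O3 benzoyl shift should not set in.

Step 4
Reactants: 6 methyl 2-O-benzoyl-6-deoxy-6-iodo-3,4-bis-O-(methoxymethyl)-α-D-mannopyranoside
Product: 7 2-O-benzoyl-5,6-dideoxy-3,4-bis-O-(methoxymethyl)-D-lyxo-hex-5-enose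
Conditions: activated Zn dust, THF–H2O (9:1), ultrasound, 40 °C
Reagents that add atoms: none
Why: Bernet–Vasella reductive fragmentation, in which zinc inserts into the C6–I bond and the organozinc expels the ring oxygen, unveiling C5=C6 and (after loss of methoxide) the C1 aldehyde in a neutral medium that esters and acetals tolerate, with C2, C3 and C4 unchanged.

Step 5
Reactants: 7 2-O-benzoyl-5,6-dideoxy-3,4-bis-O-(methoxymethyl)-D-lyxo-hex-5-enose
Product: 8 (3R,4S,5R)-4,5-bis(methoxymethoxy)hepta-1,6-dien-3-yl benzoate
Conditions: Ph3PCH3Br, KN(SiMe3)2, THF, 0 °C; then 7, −78 → 0 °C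
Reagents that add atoms: methyltriphenylphosphonium bromide, C[P+](c1ccccc1)(c1ccccc1)c1ccccc1.[Br-]
Why: Wittig methylenation, in which the unhindered ylide at −78 °C should add to the aldehyde far faster than it deprotonates the α-CH or attacks the benzoate, and no free alkoxide that could trigger acyl transfer is released on the way.

Step 6
Reactants: 8 (3R,4S,5R)-4,5-bis(methoxymethoxy)hepta-1,6-dien-3-yl benzoate
Product: 9 (1R,4R,5S)-4,5-bis(methoxymethoxy)cyclopent-2-en-1-yl benzoate
Conditions: second-generation Grubbs catalyst (H2IMes)(PCy3)Cl2Ru=CHPh (3 mol %), CH2Cl2, 40 °C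
Reagents that add atoms: none
Why: Ring-closing olefin metathesis of a 1,6-diene to a cyclopentene, driven by loss of ethylene and well known for carbohydrate-derived 3,4,5-trioxygenated heptadienes, with the three stereocentres as spectators.

Step 7
Reactants: 10 phenylmercuric chloride PhHgCl; 11 bromoform
Product: 13 phenyl(tribromomethyl)mercury PhHgCBr3, via potassium tribromomethanide 12 (not isolated)
Conditions: KOtBu, benzene, 5–10 °C
Reagents that add atoms: bromoform 11, BrC(Br)Br
Why: Standard preparation of the Seyferth reagent, in which tert-butoxide deprotonates bromoform and the tribromomethanide 12 is trapped at divalent mercury by chloride displacement faster than it sheds bromide at this temperature.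

Step 8
Reactants: 9 (1R,4R,5S)-4,5-bis(methoxymethoxy)cyclopent-2-en-1-yl benzoate; 13 phenyl(tribromomethyl)mercury PhHgCBr3
Product: 15 (1S,2R,3S,4R,5R)-6,6-dibromo-3,4-bis(methoxymethoxy)bicyclo[3.1.0]hexan-2-yl benzoate, via dibromocarbene 14 (not isolated)
Conditions: PhHgCBr3 (excess, in portions), benzene, 80 °C
Reagents that add atoms: phenyl(tribromomethyl)mercury 13, BrC(Br)(Br)[Hg]c1ccccc1
Why: Seyferth cyclopropanation, in which thermal extrusion of PhHgBr frees dibromocarbene under neutral aprotic conditions that spare the benzoate, and the concerted [2+1] addition can only give the cis-fused bicycle, expected mainly on the face opposite the O4/O5 pair (the face isomer need not be removed, see step 9).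

Step 9
Reactants: 15 (1S,2R,3S,4R,5R)-6,6-dibromo-3,4-bis(methoxymethoxy)bicyclo[3.1.0]hexan-2-yl benzoate
Product: 19 (1R,2S,5R,6S)-3-bromo-2-hydroxy-5,6-bis(methoxymethoxy)cyclohex-3-en-1-yl benzoate, via bromoallyl cation 16 (not isolated), via dioxolanylium ion 17 (not isolated), via hemiorthoester 18 (not isolated)
Conditions: AgBF4, 2,6-di-tert-butyl-4-methylpyridine, acetone–H2O (20:1), dark, 25 → 45 °C
Reagents that add atoms: water, O
Why: Monovalent silver pulls off the endo bromide of C1 (the one lying under the five-membered ring) while the shared C2–C6 bond opens in the disrotatory two-electron electrocyclic mode demanded by the Woodward–Hoffmann–DePuy rules, so strain release delivers the 2-bromoallyl cation 16 (C2–C1–C6) inside a six-membered carbocycle, and either face isomer of 15 owns such an endo bromide and gives the same planar cation. The closest known reaction type is the silver-promoted ring expansion of 6,6-dibromobicyclo[3.1.0]hexanes to 2-bromocyclohex-2-enyl derivatives with capture by an internal or external nucleophile, joined here to the acyloxonium participation familiar from the Woodward cis-hydroxylation. The cyclohexene arises not through a new C–C bond but by ring expansion (C1 swings into the ring as C2–C6 breaks), and the transient dioxolane ring of 17 closes by 5-exo attack of the benzoate carbonyl oxygen on C6. The new stereocentre C6 is controlled by C5, because a five-membered ring across C5–C6 can only be cis-fused and O6 must therefore arrive on the face of O5. Terminus selectivity (C6, not C2) rests on the only participating group sitting next to C6, on O3 and O4 being acetal ethers whose oxonium adducts would be reversible, and on a low water content that keeps bimolecular capture slow. Water then adds to the cationic carbon of 17, and hemiorthoester 18, fused to a half-chair that holds O3, O4 and O6 (pseudo)equatorial and O5 axial, should collapse by the axial-ester rule already used in step 2 to leave the benzoyl group on O5, the pyridinium buffer holding the medium in the weakly acidic range where benzoyl migration is slowest and the acetals are safe.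

Step 10
Reactants: 19 (1R,2S,5R,6S)-3-bromo-2-hydroxy-5,6-bis(methoxymethoxy)cyclohex-3-en-1-yl benzoate; 20 (tributylstannyl)methanol
Product: 21 (1R,2R,5R,6S)-2-hydroxy-3-(hydroxymethyl)-5,6-bis(methoxymethoxy)cyclohex-3-en-1-yl benzoate
Conditions: Bu3SnCH2OH, Pd(PPh3)4 (10 mol %), 1,4-dioxane, 95 °C
Reagents that add atoms: (tributylstannyl)methanol 20, CCCC[Sn](CCCC)(CCCC)CO
Why: Migita–Kosugi–Stille hydroxymethylation, in which zerovalent palladium inserts into the C1–Br bond, the stannane transfers its CH2OH group and reductive elimination forms C1–C7 under neutral conditions that leave the ester, the acetals and all stereocentres alone.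

Step 11
Reactants: 21 (1R,2R,5R,6S)-2-hydroxy-3-(hydroxymethyl)-5,6-bis(methoxymethoxy)cyclohex-3-en-1-yl benzoate; 22 benzoyl chloride
Product: 23 [(3R,4S,5R,6R)-5-(benzoyloxy)-6-hydroxy-3,4-bis(methoxymethoxy)cyclohex-1-en-1-yl]methyl benzoate
Conditions: BzCl (1.05 equiv), pyridine, CH2Cl2, −40 → −10 °C
Reagents that add atoms: benzoyl chloride 22, O=C(Cl)c1ccccc1
Why: Chemoselective acylation, in which one equivalent of acyl chloride and a weak base at low temperature should let the unhindered primary allylic O7–H react well ahead of the secondary O6–H, which is flanked by the C5 benzoate and the C1 substituent.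

Step 12
Reactants: 23 [(3R,4S,5R,6R)-5-(benzoyloxy)-6-hydroxy-3,4-bis(methoxymethoxy)cyclohex-1-en-1-yl]methyl benzoate
Product: 24 [(3R,4S,5R,6R)-5-(benzoyloxy)-3,4,6-trihydroxycyclohex-1-en-1-yl]methyl benzoate
Conditions: CF3CO2H–CH2Cl2–H2O (10:10:1), 0 °C → rt
Reagents that add atoms: none
Why: Acid hydrolysis of the two formaldehyde acetals, an acidic medium being chosen because benzoyl migration to the neighbouring cis hydroxyls is base-promoted, while the allylic C–O bonds, each flanked by further C–O bonds, should resist ionisation.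

**Compound list**

1 | methyl α-D-mannopyranoside | CO[C@@H]1[C@@H](O)[C@@H](O)[C@H](O)[C@@H](CO)O1 | starting material
2 | methyl 6-deoxy-6-iodo-α-D-mannopyranoside | CO[C@@H]1[C@@H](O)[C@@H](O)[C@H](O)[C@@H](CI)O1 | intermediate
3 | trimethyl orthobenzoate | COC(OC)(OC)c1ccccc1 | starting material
4 | methyl 6-deoxy-6-iodo-2,3-O-(α-methoxybenzylidene)-α-D-mannopyranoside (either configuration at the orthoester carbon) | CO[C@@H]1[C@H]2OC(OC)(c3ccccc3)O[C@H]2[C@H](O)[C@@H](CI)O1 | intermediate
5 | methyl 2-O-benzoyl-6-deoxy-6-iodo-α-D-mannopyranoside | CO[C@@H]1[C@@H](OC(=O)c2ccccc2)[C@@H](O)[C@H](O)[C@@H](CI)O1 | intermediate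
6 | methyl 2-O-benzoyl-6-deoxy-6-iodo-3,4-bis-O-(methoxymethyl)-α-D-mannopyranoside | CO[C@@H]1[C@@H](OC(=O)c2ccccc2)[C@@H](OCOC)[C@H](OCOC)[C@@H](CI)O1 | intermediate
7 | 2-O-benzoyl-5,6-dideoxy-3,4-bis-O-(methoxymethyl)-D-lyxo-hex-5-enose (open-chain aldehyde) | O=C[C@@H](OC(=O)c1ccccc1)[C@@H](OCOC)[C@H](OCOC)C=C | intermediate
8 | (3R,4S,5R)-4,5-bis(methoxymethoxy)hepta-1,6-dien-3-yl benzoate | C=C[C@@H](OC(=O)c1ccccc1)[C@@H](OCOC)[C@H](OCOC)C=C | intermediate
9 | (1R,4R,5S)-4,5-bis(methoxymethoxy)cyclopent-2-en-1-yl benzoate (C6=C2; O5 cis to O4, O3 trans to O4) | C1=C[C@@H](OCOC)[C@H](OCOC)[C@@H]1OC(=O)c2ccccc2 | intermediate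
10 | phenylmercuric chloride PhHgCl | Cl[Hg]c1ccccc1 | starting material
11 | bromoform | BrC(Br)Br | starting material
12 | potassium tribromomethanide KCBr3 | [K+].Br[C-](Br)Br | intermediate
13 | phenyl(tribromomethyl)mercury PhHgCBr3 | BrC(Br)(Br)[Hg]c1ccccc1 | intermediate
14 | dibromocarbene | Br[C]Br | intermediate
15 | (1S,2R,3S,4R,5R)-6,6-dibromo-3,4-bis(methoxymethoxy)bicyclo[3.1.0]hexan-2-yl benzoate (CBr2 = C1, on the face of O3, anti to O4 and O5) | BrC1(Br)[C@H]2[C@@H](OCOC)[C@H](OCOC)[C@H](OC(=O)c3ccccc3)[C@@H]12 | intermediate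
16 | 1-bromocyclohexenyl (2-bromoallyl) cation over C2–C1–C6, with C3 and C4 MOM ethers and C5 benzoate | BrC1=C[C@@H](OCOC)[C@H](OCOC)[C@H](OC(=O)c2ccccc2)[CH+]1 | intermediate
17 | 2-phenyl-1,3-dioxolan-2-ylium ion cis-fused across C5–C6 of the 1-bromocyclohexene | BrC1=C[C@@H](OCOC)[C@H](OCOC)[C@@H]2OC(c3ccccc3)=[O+][C@H]12 | intermediate
18 | 2-hydroxy-2-phenyl-1,3-dioxolane (hemiorthoester) cis-fused across C5–C6 | BrC1=C[C@@H](OCOC)[C@H](OCOC)[C@@H]2OC(O)(c3ccccc3)O[C@H]12 | intermediate
19 | (1R,2S,5R,6S)-3-bromo-2-hydroxy-5,6-bis(methoxymethoxy)cyclohex-3-en-1-yl benzoate (target numbering 3R,4S,5R,6S; O6 cis to O5) | BrC1=C[C@@H](OCOC)[C@H](OCOC)[C@H](OC(=O)c2ccccc2)[C@@H]1O | intermediate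
20 | (tributylstannyl)methanol | CCCC[Sn](CCCC)(CCCC)CO | starting material
21 | (1R,2R,5R,6S)-2-hydroxy-3-(hydroxymethyl)-5,6-bis(methoxymethoxy)cyclohex-3-en-1-yl benzoate | OCC1=C[C@@H](OCOC)[C@H](OCOC)[C@H](OC(=O)c2ccccc2)[C@@H]1O | intermediate
22 | benzoyl chloride | O=C(Cl)c1ccccc1 | starting material
23 | [(3R,4S,5R,6R)-5-(benzoyloxy)-6-hydroxy-3,4-bis(methoxymethoxy)cyclohex-1-en-1-yl]methyl benzoate | O=C(OCC1=C[C@@H](OCOC)[C@H](OCOC)[C@H](OC(=O)c2ccccc2)[C@@H]1O)c1ccccc1 | intermediate
24 | [(3R,4S,5R,6R)-5-(benzoyloxy)-3,4,6-trihydroxycyclohex-1-en-1-yl]methyl benzoate | O=C(OCC1=C[C@@H](O)[C@H](O)[C@H](OC(=O)c2ccccc2)[C@@H]1O)c1ccccc1 | target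

**Step count**

- Total step count: 12.
- Longest linear sequence: 11 (steps 1–6 and 8–12). Step 7 is a side branch.

**Steps most likely to fail**

Risk 1 (step 8). The olefin is drained of electron density by two allylic C–O bonds and is screened on both faces. Cycloaddition may therefore lag behind carbene decay and C–H insertion at the acetal CH2 groups.

The fallback sets out from 9 and moves the carbene addition ahead of the acylation.
- K2CO3 in MeOH takes off the benzoate to give the cyclopentenol F1.
- TBSCl/imidazole gives the silyl ether F2, which is more electron-rich and indifferent to base.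
- A large excess of CHBr3, 50% aq NaOH and BnEt3NCl (phase-transfer dibromocarbene) can then be used to reach the silyloxy dibromocyclopropane F3.
- Bu4NF buffered with AcOH frees the cyclopropyl carbinol F4.
- BzCl/pyridine comes back to the route at 15.

Risk 2 (step 9). External water may intercept the cation faster than the ester does, which would erode facial control at C6.

The fallback sets out from 15 and sets C6 by hydride delivery instead of anchimeric capture.
- The silver-assisted hydrolysis is run without regard to the C6 configuration to give the C6-epimeric bromocyclohexenols F5.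
- Dess–Martin periodinane converges them on the 2-bromocyclohexenone F6.
- Luche reduction (NaBH4, CeCl3·7H2O, MeOH, −78 °C) should bring hydride in from the face opposite the axial C5 benzoate. O6 is then placed cis to O5, and the route is rejoined at 19.

Risk 3 (step 5). The basic ylide may enolise the α-benzoyloxy aldehyde, with epimerisation at the future C5 or β-elimination of the neighbouring acetal oxygen.

The fallback sets out from 6 and puts the ester on only after the olefination.
- NaOMe (cat.) in MeOH removes the benzoate to give the 2-hydroxy glycoside F7.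
- Zinc fragmentation as in step 4 gives the α-hydroxy aldehyde F8.
- Excess Ph3P=CH2 gives the dienol F9. The first equivalent forms the alkoxide, which shields the α-CH as in Wittig reactions of lactols.
- BzCl/pyridine comes back to the route at 8.

**Further compounds**

F1 | step 8 | 4,5-bis(methoxymethoxy)cyclopent-2-en-1-ol (debenzoylated 9, configuration as in 9) | C1=C[C@@H](OCOC)[C@H](OCOC)[C@@H]1O
F2 | step 8 | tert-butyldimethylsilyl ether of F1 | C1=C[C@@H](OCOC)[C@H](OCOC)[C@@H]1O[Si](C)(C)C(C)(C)C
F3 | step 8 | 6,6-dibromo-3,4-bis(methoxymethoxy)-2-(tert-butyldimethylsilyloxy)bicyclo[3.1.0]hexane (configuration as in 15) | BrC1(Br)[C@H]2[C@@H](OCOC)[C@H](OCOC)[C@H](O[Si](C)(C)C(C)(C)C)[C@@H]12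
F4 | step 8 | 6,6-dibromo-3,4-bis(methoxymethoxy)bicyclo[3.1.0]hexan-2-ol (configuration as in 15) | BrC1(Br)[C@H]2[C@@H](OCOC)[C@H](OCOC)[C@H](O)[C@@H]12
F5 | step 9 | 3-bromo-2-hydroxy-5,6-bis(methoxymethoxy)cyclohex-3-en-1-yl benzoate, both C6 epimers (target numbering) | BrC1=C[C@@H](OCOC)[C@H](OCOC)[C@H](OC(=O)c2ccccc2)C1O
F6 | step 9 | 3-bromo-5,6-bis(methoxymethoxy)-2-oxocyclohex-3-en-1-yl benzoate | BrC1=C[C@@H](OCOC)[C@H](OCOC)[C@H](OC(=O)c2ccccc2)C1=O
F7 | step 5 | methyl 6-deoxy-6-iodo-3,4-bis-O-(methoxymethyl)-α-D-mannopyranoside | CO[C@@H]1[C@@H](O)[C@@H](OCOC)[C@H](OCOC)[C@@H](CI)O1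
F8 | step 5 | 5,6-dideoxy-3,4-bis-O-(methoxymethyl)-D-lyxo-hex-5-enose | O=C[C@@H](O)[C@@H](OCOC)[C@H](OCOC)C=C
F9 | step 5 | 4,5-bis(methoxymethoxy)hepta-1,6-dien-3-ol (debenzoylated 8, configuration as in 8) | C=C[C@@H](O)[C@@H](OCOC)[C@H](OCOC)C=C
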